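Start from 9.8%, the electrophile the red run still holds at 3.00 min. The flask has the red charges of electrophile and nucleophile and more free base, but raising the free base from amber to red moved that reading by just 1.3 percentage points, against a scatter of 1 point, so take red as the flask's nearest guide.

| flask | electrophile | nucleophile | free base | remark | time |
|---|---|---|---|---|---|
| amber | 0.020 M (fed, over 1.0 min) | 0.022 M | 0.030 M | run made earlier |  |
| red | 0.020 M (fed, over 1.0 min) | 0.022 M | 0.045 M | run made earlier |  |
| ochre | 0.010 M (fed, over 1.0 min) | 0.022 M | 0.060 M | run made earlier |  |
| flask | 0.020 M (fed, over 1.0 min) | 0.0220 M | 0.0600 M |  | 5.0 min |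

- amber (time / min: electrophile / %, target / %): 0.833: 50.6, 26.0; 1.50: 36.6, 40.6; 2.50: 14.8, 39.9; 3.00: 11.1, 39.4
- red (time / min: electrophile / %, target / %): 0.250: 19.5, 4.6; 0.500: 34.3, 13.1; 1.33: 38.6, 40.0; 3.00: 9.8, 42.6
- ochre (time / min: electrophile / %, target / %): 0.417: 30.7, 11.3; 1.00: 51.5, 40.2; 2.00: 13.8, 62.8; 3.00: 8.1, 69.4

(readings scatter by 1 percentage point)

- part of the electrophile that has reacted at 5.0 min
- share of the unused nucleophile that is free and not bound as protonated nucleophile, at 5.0 min

Look at what seems not to fit in red: with 1.10 equivalents of nucleophile charged, the electrophile falls by 29 points between 1.33 min and 3.00 min, while the target gains just 2.6 points. Read this as the target turning partner to the electrophile as it forms, and stop asking which partner it is: past the feed, define the late decay constant λ, the fall of ln(electrophile) per minute, a pseudo-first-order constant that counts the partners together, 0.821 min⁻¹ in red. Carried from the red reading to the asked time, this reckoning puts the electrophile of the flask near 1.90%, so estimate c near 98.1%; leave the free share as a guess, as the runs do not show it.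

The forecast gives 95% and 40%, on “about 9.5% electrophile left at 3 min, halving by 5 min”, a fall of 0.347 min⁻¹, slower than λ.

The flask gives 98.0% and 59.6%, so the forecast parts from it on the free share, by 20 points.

    electrophile + nucleophile → acid set free + target (k = 1.25 M⁻¹ s⁻¹)
    nucleophile + acid set free ⇌ protonated nucleophile, settled at all times (K = 83800 M⁻¹)
    acid set free + free base ⇌ salt of the base, settled at all times (K = 27700 M⁻¹)
    electrophile + target → side product (k = 0.746 M⁻¹ s⁻¹)
    target → over-reaction product (k = 1.94 × 10⁻⁵ s⁻¹)

Between 2.50 min and 5.00 min the electrophile of the flask falls at 0.766 min⁻¹, against the 0.821 min⁻¹ read in red. Put λ on the amber reading for a neighbour with 0.036 M free base and it gives 2.15% electrophile, where that neighbour holds 2.78%. Part of the flask's high c comes from electrophile + target turning into side product, together with acid set free joining free base as salt of the base: without the first the flask reaches 84.8%, without the second 87.0%.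

The runs are calculated for an exercise; scatter was added.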